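## Structural features

Target 26 is a (2S)-flavanone: benzo ring A is fused to the dihydropyranone ring C, which carries phenyl ring B on C2. C2 is the only stereocentre, so no stereocentres stand next to each other. Ring A is hexasubstituted: the oxygens on C8a (O1), C7 (methoxy) and C5 (hydroxyl) alternate with three carbon substituents, namely C4 on C4a and two identical arms on C6 and C8. Each arm is a 2-hydroxy-5-(2-hydroxybenzyl)benzyl group: a CH2 link from ring A to phenol ring D, which is joined para to its hydroxyl through a second CH2 to the ortho carbon of phenol ring E. Fragile points are the O1–C2 bond (β-elimination to the 2'-hydroxychalcone under base, less readily under strong acid, erases the C2 configuration), the five electron-rich phenols, and the single methyl ether on O7, which must be told apart from the other phenolic oxygens. The real difficulty is the regiochemistry of ring A: electrophilic benzylation of a phloroglucinol or of a 5,7-dioxygenated flavanone does not cleanly distinguish C6, C8 and the oxygens, and cannot by itself put the lone methyl on the oxygen between the arms. The key step exploits exactly this alternation (C8a–O, C8–arm, C7–OMe, C6–arm, C5–O, C4a–H), which a cyclobutenone/alkynyl ether benzannulation sets in one operation, with both arms entering as benzylic substituents of the same kind of alkynyl ether. Because the arms are identical, ring A before closure of ring C has a mirror plane through C4a and C7, so the two oxygens ortho to C4a are interchangeable and the group on the C5 oxygen can be chosen freely.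

## Logic of the disconnections

**26 ⇒ 25.** The four O–CH2Ph bonds of the arm ethers and the O–CH3 bond on O5 are cut. All phenols stay masked to the end as ethers that tolerate organolithium, zinc, heat and palladium chemistry, and one Lewis-acid operation removes them. The forward step must spare the O7 methyl ether (chelation to the C4 carbonyl is the discriminating element), must trap benzyl cations, and must run cold enough that ring C does not open.

**25 ⇒ 23 + 24.** The C2–aryl bond is cut. The stereocentre is then set in the last C–C bond-forming step by catalyst control on a flat, achiral chromone, and ring B comes from a commercial reagent. The forward step needs high facial selectivity on an electron-rich 5-alkoxychromone and base-free conditions so that the product cannot racemise.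

**23 ⇒ 21 (through 22).** O1–C2 and C2–C3 are cut, removing a one-carbon unit. The acetyl group and the single free ortho hydroxyl of 21 define ring C without ambiguity, since the other ortho oxygen is a methyl ether. The forward step needs only mild heat and acid.

**21 ⇒ 19.** The C4a–C4 bond is cut. C4a is the only unsubstituted carbon of ring A and by far the most nucleophilic aryl carbon in the molecule. The demand is an acylating species weak enough to ignore rings D and E (each has free positions ortho or para to a benzyloxy group) and conditions that spare benzyl ethers. A nitrile under Houben–Hoesch conditions meets both, where an acyl chloride with a strong Lewis acid would not.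

**19 ⇒ 14 + 12 (key disconnection).** The C8–C8a and C6–C7 bonds are cut, and the C4a–C8a bond is opened and re-formed. The hexasubstituted ring is reduced to a four-membered ring and an alkyne, each carrying one arm, and the regiochemistry of ring A becomes a matter of alkyne polarity. The forward step requires clean thermal opening of 14 and a [2+2] orientation that places the methoxy carbon of 12 between the arms.

**14 ⇒ 13 ⇒ 12.** The bonds that later become C8a–C6 and C4a–C5 are cut, removing a two-carbon ketene unit. Three design choices are made here: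
- The oxygen destined for C5 is carried as a methyl ether rather than a higher alkyl ether. Both halves of ring A then come from the single alkynyl ether 12 (one alkylation instead of two), and chelation-assisted chloride attack at the end occurs on a methyl group and can be run colder.
- The ketene is a dihaloketene made in the flask from an acid chloride and zinc, then dechlorinated, which avoids handling gaseous ketene at the cost of one step.
- The dechlorination is run in methanol so that any alkoxy exchange at the vinylogous ester is degenerate.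

**12 ⇒ 9 + 11 (from 10).** The CH2–C(sp) bond is cut. The forward step is an acetylide alkylation by a reactive benzylic bromide, and it must avoid excess strong base, which would isomerise the doubly activated CH2 to an allene.

**9 ⇒ 8 ⇒ 7 ⇒ 3 + 6.** After two functional-group changes at the benzylic carbon, the aryl–CH2 bond between ring D (its carbon para to oxygen) and the ring E benzylic carbon is cut. The forward sp2–sp3 cross-coupling fixes the para/ortho pattern of the diarylmethane from the substitution of the two building blocks and must tolerate the aldehyde.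

**3 ⇒ 2 ⇒ 1 and 6 ⇒ 5 ⇒ 4.** Only C–B/C–Br exchange, O-benzylation and OH-to-Br exchange remain, leading to two commercial salicyl derivatives.

## Other disconnections considered

**Alternative 1:** The cut is at the two bonds between the benzylic CH2 groups on C6 and C8 and C1 of ring D. In the forward step the doubly chloromethylated (S)-flavanone acetate A2 would be coupled at a cathode, under nickel catalysis, with two molecules of the ring D–E aryl bromide A3 to give A1, which then needs only loss of the acetate and four methoxymethyl groups.
- In its favour: the ring A pattern and the C2 configuration are bought with a natural flavanone, so neither a ring construction nor asymmetric catalysis is needed. Two C–C bonds form in one operation. The final deprotection (mild acid, mild methanolysis) is gentler than a boron Lewis acid. On stereochemistry and on step economy (roughly half the steps) this plan is the better one, provided the stereocentre survives.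
- Against it here: A2 has two benzylic chlorides, each flanked by two oxygen-bearing carbons, that ionise easily and are hard to prepare cleanly. The coupling must succeed twice at di-ortho-substituted benzylic carbons with an ortho-alkoxy aryl bromide, against reduction of C–Cl to methyl and benzylic homocoupling. The aryl ketone and aryl acetate are themselves reducible or base-labile, and any base generated near the cathode would open ring C and erode C2.
- Comparison: the regiochemistry is as unambiguous as in the chosen plan (equal). It rests, however, on chemoselectivity among several reducible groups, whereas the formation of 19 rests on the intrinsic polarity of two reactants that carry no competing functionality.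

**Alternative 2:** The cut is at the bond from each outer benzylic carbon to the ortho carbon of ring E. In the forward step the bis(phenylthiomethyl) flavanone A5 would be S-chlorinated and captured by phenol A6 as aryloxysulfonium salts. Deprotonation at the benzylic carbons would trigger two [2,3]-sigmatropic shifts (a Gassman-type ortho-alkylation) to give A4, followed by desulfurisation and acetal cleavage.
- In its favour: ortho attachment to ring E is enforced by the five-membered cyclic transition state, and ring E comes from the simplest possible source. On ortho selectivity it is the equal of the chosen plan (which buys that relationship with 4), and on mildness of the final deprotection it is better.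
- Against it here: it solves the easiest bonds of the molecule. A5 already contains rings A to D with the complete ring A pattern, so the central problem is untouched. Electrophilic chlorine would meet very electron-rich rings. The base needed for ylide formation acts on a 5-O-protected flavanone, the type most prone to ring opening. Both arms must react. Raney Ni desulfurisation can also attack the ketone or the benzylic C2–O bond. The two extra sulfur-bearing stereocentres give epimer mixtures until they are removed.
- Comparison: the pericyclic logic is as reliable in principle as that of the chosen plan, but step economy is worse (a longer route to A5 plus two steps after the key step).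

**Alternative 3:** The cut is through ring C at C4a–C4, C3–C4 and O1–C2. In the forward step the iodoresorcinol A8, carbon monoxide A9 and phenylacetylene A10 would combine under palladium catalysis (carbonylative alkynylation, then 6-endo closure of the ynone) to give flavone A7.
- In its favour: ring C and ring B arrive in one step with three bonds formed, which is better than steps 12 to 14 of the chosen plan on bond economy. The symmetry of A8 makes either hydroxyl acceptable, an equal use of the same symmetry. No stereocentre is yet at risk.
- Against it here: A7 is a flavone, so the (2S) centre must be created afterwards by enantioselective conjugate reduction of a β-aryl-β-aryloxy enone. That has thinner precedent than aryl addition to a chromone and is prone to over-reduction of the ketone. A8 still requires two arms on C4 and C6 of a 5-methoxyresorcinol while its most nucleophilic carbon stays free, which is the very problem the route to 19 solves. 5-exo closure to an aurone competes, and A9 is a toxic gas.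
- Comparison: once the reduction and the synthesis of A8 are counted, step economy is about equal, and stereocontrol is weaker than in the chosen plan.

Key step: step 11

**Assumption on the chemistry:** the palladium/pyridinooxazoline arylation of chromones is taken to follow the facial preference known for cyclic enones, in which the (S)-ligand leads to the (R)-flavanone. The (R)-ligand is therefore specified for the (2S) product.

**Abbreviations:**
- ArmBn = {2-(benzyloxy)-5-[2-(benzyloxy)benzyl]phenyl}methyl, the arm with both phenols as benzyl ethers (fragment Cc1cc(Cc2ccccc2OCc2ccccc2)ccc1OCc1ccccc1, attached through the first CH2).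
- (R)-t-BuPyOx = (R)-4-tert-butyl-2-(pyridin-2-yl)-4,5-dihydrooxazole.

## Route

Step 1
Reactants: 1 5-bromosalicylaldehyde
Product: 2 2-(benzyloxy)-5-bromobenzaldehyde
Conditions: BnBr, K2CO3, DMF, rt
Reagents that add atoms: benzyl bromide, BrCc1ccccc1
Why: Williamson etherification of the acidic salicyl phenol; the benzyl ether withstands all later base, organometal, thermal and palladium steps and is removable with BCl3 at low temperature.

Step 2
Reactants: 2 2-(benzyloxy)-5-bromobenzaldehyde
Product: 3 2-(benzyloxy)-5-(4,4,5,5-tetramethyl-1,3,2-dioxaborolan-2-yl)benzaldehyde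
Conditions: B2pin2, PdCl2(dppf), KOAc, 1,4-dioxane, 85 °C
Reagents that add atoms: bis(pinacolato)diboron, CC1(C)OB(OC1(C)C)B1OC(C)(C)C(C)(C)O1
Why: Miyaura borylation of an aryl bromide; the weak acetate base leaves the aldehyde alone and suppresses biaryl formation.

Step 3
Reactants: 4 2-hydroxybenzyl alcohol
Product: 5 2-(benzyloxy)benzyl alcohol
Conditions: BnBr, K2CO3, acetone, reflux
Reagents that add atoms: benzyl bromide, BrCc1ccccc1
Why: Williamson etherification; carbonate deprotonates only the phenol, so the benzylic alcohol stays free.

Step 4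
Reactants: 5 2-(benzyloxy)benzyl alcohol
Product: 6 2-(benzyloxy)benzyl bromide
Conditions: PBr3, CH2Cl2, 0 °C
Reagents that add atoms: phosphorus tribromide, BrP(Br)Br
Why: Conversion of a benzylic alcohol to the bromide through the phosphite ester; the electron-rich bromide should be used promptly.

Step 5
Reactants: 3 2-(benzyloxy)-5-(4,4,5,5-tetramethyl-1,3,2-dioxaborolan-2-yl)benzaldehyde; 6 2-(benzyloxy)benzyl bromide
Product: 7 2-(benzyloxy)-5-[2-(benzyloxy)benzyl]benzaldehyde
Conditions: Pd(PPh3)4, K2CO3, THF/H2O, 70 °C
Reagents that add atoms: none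
Why: Suzuki–Miyaura sp2–sp3 coupling; oxidative addition to the benzylic bromide is fast, the benzylpalladium intermediate has no β-hydrogen, and the aldehyde is inert.

Step 6
Reactants: 7 2-(benzyloxy)-5-[2-(benzyloxy)benzyl]benzaldehyde
Product: 8 {2-(benzyloxy)-5-[2-(benzyloxy)benzyl]phenyl}methanol
Conditions: NaBH4, MeOH/THF, 0 °C
Reagents that add atoms: none
Why: Hydride reduction of an aryl aldehyde; no other reducible group is present.

Step 7
Reactants: 8 {2-(benzyloxy)-5-[2-(benzyloxy)benzyl]phenyl}methanol
Product: 9 1-(benzyloxy)-4-[2-(benzyloxy)benzyl]-2-(bromomethyl)benzene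
Conditions: PBr3, CH2Cl2, 0 °C
Reagents that add atoms: phosphorus tribromide, BrP(Br)Br
Why: Same benzylic alcohol-to-bromide exchange as in step 4; aryl benzyl ethers and the diarylmethane are inert to PBr3 at 0 °C.

Step 8
Reactants: 10 chloroacetaldehyde dimethyl acetal; 9 1-(benzyloxy)-4-[2-(benzyloxy)benzyl]-2-(bromomethyl)benzene
Product: 12 1-methoxy-3-{2-(benzyloxy)-5-[2-(benzyloxy)benzyl]phenyl}prop-1-yne, via lithium methoxyacetylide 11 (not isolated)
Conditions: Et2NH, n-BuLi, THF, 0 °C, then 10; then 9, DMPU, −78 °C → 0 °C
Reagents that add atoms: none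
Why: Lithium diethylamide removes methanol and HCl from the α-chloroacetal and deprotonates the resulting methoxyacetylene; the acetylide is then alkylated by the benzylic bromide (SN2 acetylide alkylation). A slight excess of 10 over the amide leaves no free strong base to isomerise the propargylic-benzylic CH2 of 12 to an allenyl ether.

Step 9
Reactants: 12 1-methoxy-3-{2-(benzyloxy)-5-[2-(benzyloxy)benzyl]phenyl}prop-1-yne
Product: 13 4,4-dichloro-3-methoxy-2-(ArmBn)cyclobut-2-en-1-one
Conditions: Cl3CCOCl, Zn–Cu couple, DME, Et2O, rt
Reagents that add atoms: trichloroacetyl chloride, O=C(Cl)C(Cl)(Cl)Cl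
Why: [2+2] cycloaddition of dichloroketene, made in the flask by zinc dechlorination of the acid chloride, with the electron-rich alkynyl ether; the alkyne carbon remote from oxygen attacks the central ketene carbon, so the carbonyl ends up next to the arm-bearing carbon. DME ties up ZnCl2, and no gaseous ketene is handled.

Step 10
Reactants: 13 4,4-dichloro-3-methoxy-2-(ArmBn)cyclobut-2-en-1-one
Product: 14 3-methoxy-2-(ArmBn)cyclobut-2-en-1-one
Conditions: Zn dust, AcOH, TMEDA, MeOH, 0 °C → rt
Reagents that add atoms: none
Why: Reductive dechlorination of an α,α-dichloroketone through zinc enolates, buffered by TMEDA/AcOH to avoid over-reduction; methanol as solvent makes any alkoxy exchange at the vinylogous ester degenerate.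

Step 11
Reactants: 14 3-methoxy-2-(ArmBn)cyclobut-2-en-1-one; 12 1-methoxy-3-{2-(benzyloxy)-5-[2-(benzyloxy)benzyl]phenyl}prop-1-yne
Product: 19 3,5-dimethoxy-2,4-bis(ArmBn)phenol, via vinylketene 15 (not isolated), via 4-alkenylcyclobutenone 16 (not isolated), via dienylketene 17 (not isolated), via cyclohexadienone 18 (not isolated)
Conditions: 12 (1.3 equiv), degassed toluene, sealed tube, 110 °C then 140 °C; then KOH, MeOH/THF, rt
Reagents that add atoms: none
Why: Danheiser benzannulation of a cyclobutenone with an alkynyl ether, a cascade of four pericyclic events. Conrotatory four-electron opening of 14 breaks the C4a–C8a bond and gives vinylketene 15. 15 then adds across 12 in a regiospecific [2+2] cycloaddition: the alkyne carbon remote from oxygen, made nucleophilic by the methoxy group, attacks the central ketene carbon (C8–C8a bond) and the oxygen-bearing alkyne carbon closes onto the ketene α-carbon (C6–C7 bond), giving 16, whose quaternary carbon is only a transient racemic stereocentre. A second four-electron opening of 16 gives dienylketene 17, and thermal disrotatory six-electron electrocyclisation re-forms C4a–C8a and closes ring A as 18, which tautomerises irreversibly to phenol 19, so no stereocentre remains. The only selectivity needed is the orientation of the [2+2] step; the polarisation of the ynol ether secures it, placing the methoxy group on C7 between the two arms and leaving the hydroxyl on C8a beside the unsubstituted C4a. 12 is a methyl ether, so no retro-ene loss of an alkene to a ketene can compete at the reaction temperature, and the vinylogous-ester stabilisation of 14 is the reason for the higher final temperature. The closing KOH treatment only cleaves any aryl ester formed if 19 captures 15.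

Step 12
Reactants: 19 3,5-dimethoxy-2,4-bis(ArmBn)phenol
Product: 21 1-[2-hydroxy-4,6-dimethoxy-3,5-bis(ArmBn)phenyl]ethan-1-one, via ketiminium chloride 20 (not isolated)
Conditions: MeCN, ZnCl2, HCl (g), Et2O, 0 °C; then H2O, 80 °C
Reagents that add atoms: acetonitrile, CC#N; water, O
Why: Houben–Hoesch acylation: the nitrilium electrophile is weak and reacts only with the trioxygenated ring A at its single free carbon (ortho to OH and OMe, para to OMe), not with the mono-alkoxy rings D and E. Aryl benzyl ethers tolerate HCl/ZnCl2 in ether, and aqueous heating hydrolyses the ketiminium salt to the ketone.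

Step 13
Reactants: 21 1-[2-hydroxy-4,6-dimethoxy-3,5-bis(ArmBn)phenyl]ethan-1-one
Product: 23 5,7-dimethoxy-6,8-bis(ArmBn)-4H-chromen-4-one, via enaminone 22 (not isolated)
Conditions: Me2NCH(OMe)2, toluene, 100 °C; then conc. HCl, CH2Cl2, rt
Reagents that add atoms: N,N-dimethylformamide dimethyl acetal, COC(OC)N(C)C
Why: Condensation of the methyl ketone with the amide acetal gives the enaminone; acid then triggers addition of the ortho hydroxyl to the β-carbon and loss of dimethylamine (standard chromone synthesis from 2-hydroxyacetophenones). Only one ortho oxygen is free, so a single chromone can form.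

Step 14
Reactants: 23 5,7-dimethoxy-6,8-bis(ArmBn)-4H-chromen-4-one; 24 phenylboronic acid
Product: 25 (2S)-5,7-dimethoxy-6,8-bis(ArmBn)-2-phenylchroman-4-one
Conditions: Pd(OCOCF3)2 (5 mol %), (R)-t-BuPyOx (6 mol %), NH4PF6, H2O, ClCH2CH2Cl, 60 °C
Reagents that add atoms: none
Why: Enantioselective conjugate addition of an arylboronic acid to a chromone under cationic divalent palladium/pyridinooxazoline catalysis: transmetalation, insertion of C2=C3 into the Pd–phenyl bond with phenyl going to C2, and protonation of the palladium enolate by water. The tert-butyl group of the ligand blocks one enantioface so that the (2S) centre is set, and the absence of base prevents racemisation by ring opening.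

Step 15
Reactants: 25 (2S)-5,7-dimethoxy-6,8-bis(ArmBn)-2-phenylchroman-4-one
Product: 26 (2S)-5-hydroxy-6,8-bis[2-hydroxy-5-(2-hydroxybenzyl)benzyl]-7-methoxy-2-phenylchroman-4-one
Conditions: BCl3, C6HMe5, CH2Cl2, −78 °C → 0 °C; then MeOH, aq. NaHCO3
Reagents that add atoms: none
Why: Lewis-acid ether cleavage: at −78 °C BCl3 ionises the four aryl benzyl ethers and pentamethylbenzene traps the benzyl cations by Friedel–Crafts alkylation before they can attack the phenol rings. On warming, the boron chelate between the C4 carbonyl and O5 directs chloride to the peri methyl group only, so the non-chelated O7 methyl ether is kept; C2 is not touched and the chelated ketone disfavours ring opening.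

## Compound list

1 | 5-bromosalicylaldehyde | O=Cc1cc(Br)ccc1O | starting material
2 | 2-(benzyloxy)-5-bromobenzaldehyde | O=Cc1cc(Br)ccc1OCc1ccccc1 | intermediate
3 | 2-(benzyloxy)-5-(4,4,5,5-tetramethyl-1,3,2-dioxaborolan-2-yl)benzaldehyde | O=Cc1cc(B2OC(C)(C)C(C)(C)O2)ccc1OCc1ccccc1 | intermediate
4 | 2-hydroxybenzyl alcohol | OCc1ccccc1O | starting material
5 | 2-(benzyloxy)benzyl alcohol | OCc1ccccc1OCc1ccccc1 | intermediate
6 | 2-(benzyloxy)benzyl bromide | BrCc1ccccc1OCc1ccccc1 | intermediate
7 | 2-(benzyloxy)-5-[2-(benzyloxy)benzyl]benzaldehyde | O=Cc1cc(Cc2ccccc2OCc2ccccc2)ccc1OCc1ccccc1 | intermediate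
8 | {2-(benzyloxy)-5-[2-(benzyloxy)benzyl]phenyl}methanol | OCc1cc(Cc2ccccc2OCc2ccccc2)ccc1OCc1ccccc1 | intermediate
9 | 1-(benzyloxy)-4-[2-(benzyloxy)benzyl]-2-(bromomethyl)benzene (ArmBn bromide) | BrCc1cc(Cc2ccccc2OCc2ccccc2)ccc1OCc1ccccc1 | intermediate
10 | chloroacetaldehyde dimethyl acetal | COC(CCl)OC | starting material
11 | lithium methoxyacetylide | [Li]C#COC | intermediate
12 | 1-methoxy-3-{2-(benzyloxy)-5-[2-(benzyloxy)benzyl]phenyl}prop-1-yne | COC#CCc1cc(Cc2ccccc2OCc2ccccc2)ccc1OCc1ccccc1 | intermediate
13 | 4,4-dichloro-3-methoxy-2-(ArmBn)cyclobut-2-en-1-one | COC1=C(Cc3cc(Cc4ccccc4OCc4ccccc4)ccc3OCc3ccccc3)C(=O)C1(Cl)Cl | intermediate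
14 | 3-methoxy-2-(ArmBn)cyclobut-2-en-1-one | COC1=C(Cc3cc(Cc4ccccc4OCc4ccccc4)ccc3OCc3ccccc3)C(=O)C1 | intermediate
15 | 3-methoxy-2-(ArmBn)buta-1,3-dien-1-one (vinylketene) | C=C(OC)C(Cc3cc(Cc4ccccc4OCc4ccccc4)ccc3OCc3ccccc3)=C=O | intermediate
16 | 3-methoxy-4-(1-methoxyethenyl)-2,4-bis(ArmBn)cyclobut-2-en-1-one (racemic) | O=C1C(Cc3cc(Cc4ccccc4OCc4ccccc4)ccc3OCc3ccccc3)=C(OC)C1(Cc3cc(Cc4ccccc4OCc4ccccc4)ccc3OCc3ccccc3)C(OC)=C | intermediate
17 | 3,5-dimethoxy-2,4-bis(ArmBn)hexa-1,3,5-trien-1-one (dienylketene) | O=C=C(Cc3cc(Cc4ccccc4OCc4ccccc4)ccc3OCc3ccccc3)C(OC)=C(Cc3cc(Cc4ccccc4OCc4ccccc4)ccc3OCc3ccccc3)C(OC)=C | intermediate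
18 | 3,5-dimethoxy-2,4-bis(ArmBn)cyclohexa-2,4-dien-1-one | O=C1CC(OC)=C(Cc3cc(Cc4ccccc4OCc4ccccc4)ccc3OCc3ccccc3)C(OC)=C1Cc3cc(Cc4ccccc4OCc4ccccc4)ccc3OCc3ccccc3 | intermediate
19 | 3,5-dimethoxy-2,4-bis(ArmBn)phenol | COc1cc(O)c(Cc3cc(Cc4ccccc4OCc4ccccc4)ccc3OCc3ccccc3)c(OC)c1Cc3cc(Cc4ccccc4OCc4ccccc4)ccc3OCc3ccccc3 | intermediate
20 | 1-[2-hydroxy-4,6-dimethoxy-3,5-bis(ArmBn)phenyl]ethan-1-iminium chloride | CC(=[NH2+])c1c(O)c(Cc3cc(Cc4ccccc4OCc4ccccc4)ccc3OCc3ccccc3)c(OC)c(Cc3cc(Cc4ccccc4OCc4ccccc4)ccc3OCc3ccccc3)c1OC.[Cl-] | intermediate
21 | 1-[2-hydroxy-4,6-dimethoxy-3,5-bis(ArmBn)phenyl]ethan-1-one | CC(=O)c1c(O)c(Cc3cc(Cc4ccccc4OCc4ccccc4)ccc3OCc3ccccc3)c(OC)c(Cc3cc(Cc4ccccc4OCc4ccccc4)ccc3OCc3ccccc3)c1OC | intermediate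
22 | (E)-3-(dimethylamino)-1-[2-hydroxy-4,6-dimethoxy-3,5-bis(ArmBn)phenyl]prop-2-en-1-one | CN(C)/C=C/C(=O)c1c(O)c(Cc3cc(Cc4ccccc4OCc4ccccc4)ccc3OCc3ccccc3)c(OC)c(Cc3cc(Cc4ccccc4OCc4ccccc4)ccc3OCc3ccccc3)c1OC | intermediate
23 | 5,7-dimethoxy-6,8-bis(ArmBn)-4H-chromen-4-one | O=c1ccoc2c(Cc3cc(Cc4ccccc4OCc4ccccc4)ccc3OCc3ccccc3)c(OC)c(Cc3cc(Cc4ccccc4OCc4ccccc4)ccc3OCc3ccccc3)c(OC)c12 | intermediate
24 | phenylboronic acid | OB(O)c1ccccc1 | starting material
25 | (2S)-5,7-dimethoxy-6,8-bis(ArmBn)-2-phenylchroman-4-one | O=C1C[C@@H](c2ccccc2)Oc2c(Cc3cc(Cc4ccccc4OCc4ccccc4)ccc3OCc3ccccc3)c(OC)c(Cc3cc(Cc4ccccc4OCc4ccccc4)ccc3OCc3ccccc3)c(OC)c12 | intermediate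
26 | 5''-(2''''-hydroxybenzyl)uvarinol, (2S)-5-hydroxy-6,8-bis[2-hydroxy-5-(2-hydroxybenzyl)benzyl]-7-methoxy-2-phenylchroman-4-one | COc1c(Cc2cc(Cc3ccccc3O)ccc2O)c(O)c2c(c1Cc1cc(Cc3ccccc3O)ccc1O)O[C@H](c1ccccc1)CC2=O | target

## Step count and least certain steps

Total: 15 steps. Longest linear sequence: 13 steps (1, 2, 5, 6, 7, 8, 9, 10, 11, 12, 13, 14, 15); steps 3 and 4 form the side branch.

**Step 11 (key step).**
- Process at risk: the first electrocyclic opening. The methoxy group on C3 stabilises 14 as a vinylogous ester, so opening to 15 may need temperatures at which 12 begins to isomerise at its doubly activated CH2, or at which 15 is lost to dimerisation or to acylation of 19. Incomplete opening of 16 is the second possibility.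
- Fallback, setting out from 9 and coming back at 21: ring A is bought and not built. 2',6'-Dihydroxy-4'-methoxyacetophenone F1 would be C-benzylated twice with 9 (NaOMe, MeOH/toluene; the protic medium favours C- over O-alkylation, and the two positions flanking the methoxy group are the only free ring carbons) to give 1-[2,6-dihydroxy-4-methoxy-3,5-bis(ArmBn)phenyl]ethan-1-one F2. The two hydroxyls of F2 are equivalent. One equivalent of dimethyl sulfate with K2CO3 in acetone should methylate only one of them, because the remaining hydroxyl is then locked in the hydrogen bond to the carbonyl. This gives 21 and by-passes steps 8 to 12.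

**Step 8.**
- Process at risk: competitive N-benzylation of the diethylamine released during acetylide formation, and base-mediated propargyl-to-allenyl isomerisation of the product.
- Fallback, setting out from 9 and coming back at 12: amine-free generation of 11 from (E)-1,2-dichloro-1-methoxyethene F3 (from trichloroethylene, methanol and KH) with two equivalents of n-BuLi at −78 °C (elimination, then chlorine–lithium exchange), followed by the same alkylation of 9 in THF/DMPU.

**Step 12.**
- Process at risk: slow C-acylation at the hindered last position of ring A, diversion to an O-imidate at the phenol, or gradual loss of benzyl ethers on long exposure to HCl/ZnCl2.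
- Fallback, setting out from 19 and coming back at 23: Vilsmeier–Haack formylation (POCl3, DMF; aqueous NaOAc), whose weak electrophile again selects ring A, would give 2-hydroxy-4,6-dimethoxy-3,5-bis(ArmBn)benzaldehyde F4. Addition of ethynylmagnesium bromide would give 1-[2-hydroxy-4,6-dimethoxy-3,5-bis(ArmBn)phenyl]prop-2-yn-1-ol F5, and MnO2 oxidation would give 1-[2-hydroxy-4,6-dimethoxy-3,5-bis(ArmBn)phenyl]prop-2-yn-1-one F6. F6 should close to 23 on exposure to diethylamine in ethanol (conjugate addition, then addition–elimination by the phenol).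

**Step 14.**
- Process at risk: sluggish insertion of the electron-rich, 5-alkoxy-substituted chromone, so that protodeboronation and biphenyl formation outrun the addition; or reduced facial discrimination because the C8 arm sits close to the reacting alkene.
- Fallback, setting out from 21 and coming back at 25: Claisen acylation of 21 (LiN(SiMe3)2, 3 equiv, then benzoyl chloride) would give 1-[2-hydroxy-4,6-dimethoxy-3,5-bis(ArmBn)phenyl]-3-phenylpropane-1,3-dione F7. Asymmetric transfer hydrogenation with RuCl(p-cymene)[(R,R)-TsDPEN] in HCO2H/Et3N should reduce the unhindered benzoyl carbonyl to (3R)-3-hydroxy-1-[2-hydroxy-4,6-dimethoxy-3,5-bis(ArmBn)phenyl]-3-phenylpropan-1-one F8. Mitsunobu cyclisation (PPh3, DIAD, THF, 0 °C) would close O1–C2 with inversion to give 25.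

**Step 15.**
- Process at risk: loss of the C7 methyl ether (boron delivered by neighbouring arm aryloxyboron groups once the benzyl groups have gone), erosion of the C2 configuration through Lewis-acid-induced opening of ring C at the temperature needed for the peri demethylation, or C-benzylation of the phenol rings if cation trapping is incomplete.
- Fallback, setting out from 23 and coming back at 26: the peri demethylation is moved to a stage without a stereocentre. MgI2·OEt2 (chelation-controlled, ordinary aryl benzyl ethers untouched) would give 5-hydroxy-7-methoxy-6,8-bis(ArmBn)-4H-chromen-4-one F9. The same Pd(OCOCF3)2/(R)-t-BuPyOx addition of 24 would give (2S)-5-hydroxy-7-methoxy-6,8-bis(ArmBn)-2-phenylchroman-4-one F10. Neutral hydrogenolysis (H2, Pd/C, EtOAc) would then remove the four benzyl groups to give 26.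

## Further compounds

F1 | step 11 | 2',6'-dihydroxy-4'-methoxyacetophenone | CC(=O)c1c(O)cc(OC)cc1O
F2 | step 11 | 1-[2,6-dihydroxy-4-methoxy-3,5-bis(ArmBn)phenyl]ethan-1-one | CC(=O)c1c(O)c(Cc3cc(Cc4ccccc4OCc4ccccc4)ccc3OCc3ccccc3)c(OC)c(Cc3cc(Cc4ccccc4OCc4ccccc4)ccc3OCc3ccccc3)c1O
F3 | step 8 | (E)-1,2-dichloro-1-methoxyethene | CO/C(Cl)=C\Cl
F4 | step 12 | 2-hydroxy-4,6-dimethoxy-3,5-bis(ArmBn)benzaldehyde | O=Cc1c(O)c(Cc3cc(Cc4ccccc4OCc4ccccc4)ccc3OCc3ccccc3)c(OC)c(Cc3cc(Cc4ccccc4OCc4ccccc4)ccc3OCc3ccccc3)c1OC
F5 | step 12 | 1-[2-hydroxy-4,6-dimethoxy-3,5-bis(ArmBn)phenyl]prop-2-yn-1-ol (racemic) | C#CC(O)c1c(O)c(Cc3cc(Cc4ccccc4OCc4ccccc4)ccc3OCc3ccccc3)c(OC)c(Cc3cc(Cc4ccccc4OCc4ccccc4)ccc3OCc3ccccc3)c1OC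
F6 | step 12 | 1-[2-hydroxy-4,6-dimethoxy-3,5-bis(ArmBn)phenyl]prop-2-yn-1-one | C#CC(=O)c1c(O)c(Cc3cc(Cc4ccccc4OCc4ccccc4)ccc3OCc3ccccc3)c(OC)c(Cc3cc(Cc4ccccc4OCc4ccccc4)ccc3OCc3ccccc3)c1OC
F7 | step 14 | 1-[2-hydroxy-4,6-dimethoxy-3,5-bis(ArmBn)phenyl]-3-phenylpropane-1,3-dione | O=C(CC(=O)c1ccccc1)c1c(O)c(Cc3cc(Cc4ccccc4OCc4ccccc4)ccc3OCc3ccccc3)c(OC)c(Cc3cc(Cc4ccccc4OCc4ccccc4)ccc3OCc3ccccc3)c1OC
F8 | step 14 | (3R)-3-hydroxy-1-[2-hydroxy-4,6-dimethoxy-3,5-bis(ArmBn)phenyl]-3-phenylpropan-1-one | O=C(C[C@@H](O)c1ccccc1)c1c(O)c(Cc3cc(Cc4ccccc4OCc4ccccc4)ccc3OCc3ccccc3)c(OC)c(Cc3cc(Cc4ccccc4OCc4ccccc4)ccc3OCc3ccccc3)c1OC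
F9 | step 15 | 5-hydroxy-7-methoxy-6,8-bis(ArmBn)-4H-chromen-4-one | O=c1ccoc2c(Cc3cc(Cc4ccccc4OCc4ccccc4)ccc3OCc3ccccc3)c(OC)c(Cc3cc(Cc4ccccc4OCc4ccccc4)ccc3OCc3ccccc3)c(O)c12
F10 | step 15 | (2S)-5-hydroxy-7-methoxy-6,8-bis(ArmBn)-2-phenylchroman-4-one | O=C1C[C@@H](c2ccccc2)Oc2c(Cc3cc(Cc4ccccc4OCc4ccccc4)ccc3OCc3ccccc3)c(OC)c(Cc3cc(Cc4ccccc4OCc4ccccc4)ccc3OCc3ccccc3)c(O)c12
A1 | alternative 1 | (2S)-5-acetoxy-7-methoxy-6,8-bis{2-(methoxymethoxy)-5-[2-(methoxymethoxy)benzyl]benzyl}-2-phenylchroman-4-one | O=C1C[C@@H](c2ccccc2)Oc2c(Cc3cc(Cc4ccccc4OCOC)ccc3OCOC)c(OC)c(Cc3cc(Cc4ccccc4OCOC)ccc3OCOC)c(OC(C)=O)c12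
A2 | alternative 1 | (2S)-5-acetoxy-6,8-bis(chloromethyl)-7-methoxy-2-phenylchroman-4-one | O=C1C[C@@H](c2ccccc2)Oc2c(CCl)c(OC)c(CCl)c(OC(C)=O)c12
A3 | alternative 1 | 2-bromo-1-(methoxymethoxy)-4-[2-(methoxymethoxy)benzyl]benzene | COCOc1ccc(Cc2ccccc2OCOC)cc1Br
A4 | alternative 2 | (2S)-7-methoxy-5-(methoxymethoxy)-6,8-bis{5-[(2-hydroxyphenyl)(phenylthio)methyl]-2-(methoxymethoxy)benzyl}-2-phenylchroman-4-one (epimers at the two sulfur-bearing carbons) | O=C1C[C@@H](c2ccccc2)Oc2c(Cc3cc(C(Sc4ccccc4)c4ccccc4O)ccc3OCOC)c(OC)c(Cc3cc(C(Sc4ccccc4)c4ccccc4O)ccc3OCOC)c(OCOC)c12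
A5 | alternative 2 | (2S)-7-methoxy-5-(methoxymethoxy)-6,8-bis{2-(methoxymethoxy)-5-[(phenylthio)methyl]benzyl}-2-phenylchroman-4-one | O=C1C[C@@H](c2ccccc2)Oc2c(Cc3cc(CSc4ccccc4)ccc3OCOC)c(OC)c(Cc3cc(CSc4ccccc4)ccc3OCOC)c(OCOC)c12
A6 | alternative 2 | phenol | Oc1ccccc1
A7 | alternative 3 | 5-hydroxy-7-methoxy-6,8-bis{2-(methoxymethoxy)-5-[2-(methoxymethoxy)benzyl]benzyl}-2-phenyl-4H-chromen-4-one | O=c1cc(-c2ccccc2)oc2c(Cc3cc(Cc4ccccc4OCOC)ccc3OCOC)c(OC)c(Cc3cc(Cc4ccccc4OCOC)ccc3OCOC)c(O)c12
A8 | alternative 3 | 2-iodo-5-methoxy-4,6-bis{2-(methoxymethoxy)-5-[2-(methoxymethoxy)benzyl]benzyl}benzene-1,3-diol | Oc1c(I)c(O)c(Cc3cc(Cc4ccccc4OCOC)ccc3OCOC)c(OC)c1Cc3cc(Cc4ccccc4OCOC)ccc3OCOC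
A9 | alternative 3 | carbon monoxide | [C-]#[O+]
A10 | alternative 3 | phenylacetylene | C#Cc1ccccc1
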